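## Retrosynthetic overview

1. The azepane is closed last by ring-closing metathesis (RCM) of an N-allyl/C-allyl diene; one hydrogenation then saturates the ring and frees the tertiary OH from its benzyl ether.
2. The spiro-pyrrolidine comes before it: a Boc-carbamate nitrogen closes onto a cyclopentene (seleno-amidocyclisation) to make the N-bearing quaternary carbon, and the C–Se bond is exchanged for allyl by radical allylation.
3. Convergent union: Negishi coupling of an alkylzinc (amino-lactone fragment 2) with a bicyclic enol triflate (fragment 1).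
4. Fragment 1 (cyclopentane plus hydroxy-methyl lactone) comes from enantiopure (1R,5S)-2-oxabicyclo[3.3.0]oct-6-en-3-one: convex-face hydroxylation and methylation, allylic oxidation, ethyl addition with oxidative transposition, hydrogenation, triflation.
5. Fragment 2 comes from N-Boc-L-homoserine: vinyl ketone, CBS reduction, methacrylate RCM to the butenolide, cis-hydrogenation, iodide. Ring order: cyclopentane/fused lactone (in the starting lactone) → pendant lactone (RCM) → pyrrolidine → azepane (RCM).

Assumption: both starting materials are bought as single enantiomers; bicyclic numbering is O2, C1 (O–CH), C3 (C=O), C4–C8; exo = convex face (side of H-1 and H-5), endo = concave face.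

## Route

Step 1
Reactants: 1 (1R,5S)-2-oxabicyclo[3.3.0]oct-6-en-3-one
Product: 3 exo-hydroxy lactone, via potassium enolate 2 (not isolated)
Conditions: KN(SiMe3)2, THF, −78 °C; then 2-(phenylsulfonyl)-3-phenyloxaziridine, −78 °C; AcOH quench
Reagents that add atoms: 2-(phenylsulfonyl)-3-phenyloxaziridine, O=S(=O)(N1OC1c1ccccc1)c1ccccc1
Why: Enolate α-hydroxylation (Davis oxidation) occurs on the convex face of the lactone enolate to give the exo alcohol; this centre is re-made in step 3, so its configuration is not critical.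

Step 2
Reactants: 3 exo-hydroxy lactone
Product: 4 exo-benzyloxy lactone
Conditions: BnBr, Ag2O, CH2Cl2, rt, dark
Reagents that add atoms: benzyl bromide, BrCc1ccccc1
Why: Ag2O-promoted Williamson etherification protects the secondary alcohol under non-basic conditions that leave the lactone intact.

Step 3
Reactants: 4 exo-benzyloxy lactone
Product: 6 endo-benzyloxy exo-methyl lactone, via lithium enolate 5 (not isolated)
Conditions: LiN(iPr)2, THF, −78 °C; then MeI, DMPU, −78 → −40 °C
Reagents that add atoms: iodomethane, CI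
Why: Enolate alkylation of the α-alkoxy lactone: MeI attacks the planar enolate from the convex face, so methyl ends exo and benzyloxy endo, which sets the quaternary carbinol carbon as in the target.

Step 4
Reactants: 6 endo-benzyloxy exo-methyl lactone
Product: 7 enedione (8-oxo-6-ene)
Conditions: CrO3, 3,5-dimethylpyrazole, CH2Cl2, −20 °C
Reagents that add atoms: chromium trioxide, O=[Cr](=O)=O
Why: Allylic oxidation converts the only allylic CH2 (C8) into the conjugated ketone; the other allylic position is a hindered tertiary ring-fusion C–H that cannot give a ketone.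

Step 5
Reactants: 7 enedione (8-oxo-6-ene)
Product: 8 tertiary allylic alcohol
Conditions: EtMgBr, CeCl3, THF, −78 °C; cold 1 M HCl quench
Reagents that add atoms: ethylmagnesium bromide, CC[Mg]Br
Why: 1,2-Addition of the weakly basic organocerium reagent to the enone carbonyl (no enolisation, no attack on the lactone) gives the tertiary allylic alcohol; this carbinol centre is planarised in step 6.

Step 6
Reactants: 8 tertiary allylic alcohol
Product: 9 transposed enone (8-ethyl-7-en-6-one)
Conditions: pyridinium chlorochromate [C5H5NH][CrO3Cl], 4 Å molecular sieves, CH2Cl2, rt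
Reagents that add atoms: pyridinium chlorochromate, [O-][Cr](=O)(=O)Cl.c1cc[nH+]cc1
Why: Dauben-type oxidative 1,3-transposition: the allylic chromate ester undergoes a [3,3] shift and is oxidised, which places the carbonyl at C6 and ethyl on the β-carbon C8.

Step 7
Reactants: 9 transposed enone (8-ethyl-7-en-6-one)
Product: 10 saturated keto lactone (endo-ethyl)
Conditions: H2 (1 atm), Pd/C, pyridine, EtOAc, rt
Reagents that add atoms: none
Why: Catalytic hydrogenation of the enone C=C from the convex face puts H-8 exo and therefore ethyl endo (cis to the lactone oxygen); pyridine suppresses benzyl ether hydrogenolysis.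

Step 8
Reactants: 10 saturated keto lactone (endo-ethyl)
Product: 12 enol triflate, via potassium enolate 11 (not isolated)
Conditions: KN(SiMe3)2, THF, −78 °C; then PhN(SO2CF3)2, −78 → 0 °C; AcOH quench
Reagents that add atoms: N-phenylbis(trifluoromethanesulfonimide), FC(F)(F)S(=O)(=O)N(c1ccccc1)S(=O)(=O)C(F)(F)F
Why: Kinetic deprotonation at the unhindered C7 methylene (not the hindered ring-fusion C5–H, whose enolate would expel the lactone carboxylate) and enolate O-triflation give the C6=C7 enol triflate.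

Step 9
Reactants: 13 N-Boc-L-homoserine
Product: 14 N-Boc-O-benzyl-L-homoserine
Conditions: NaH (2.2 equiv), DMF, 0 °C; BnBr; then aq. HCl to pH 3
Reagents that add atoms: benzyl bromide, BrCc1ccccc1
Why: Williamson etherification of the carboxylate/alkoxide dianion benzylates the more nucleophilic alkoxide and leaves the stereocentre untouched.

Step 10
Reactants: 14 N-Boc-O-benzyl-L-homoserine
Product: 15 Weinreb amide
Conditions: MeNH(OMe)·HCl, EDC·HCl, HOBt, iPr2NEt, CH2Cl2, 0 °C → rt
Reagents that add atoms: N,O-dimethylhydroxylamine hydrochloride, CNOC.Cl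
Why: Carbodiimide amide coupling gives the Weinreb amide, with HOBt suppressing racemisation of the carbamate-protected α-centre.

Step 11
Reactants: 15 Weinreb amide
Product: 16 vinyl ketone
Conditions: CH2=CHMgBr (3 equiv), THF, −78 → 0 °C; inverse quench into cold 1 M HCl
Reagents that add atoms: vinylmagnesium bromide, C=C[Mg]Br
Why: Weinreb ketone synthesis: the magnesium chelate stops at mono-addition and releases the enone only on the acidic quench, which also keeps the freed MeNH(OMe) from adding to it.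

Step 12
Reactants: 16 vinyl ketone
Product: 17 syn allylic alcohol
Conditions: (S)-2-methyl-CBS-oxazaborolidine (20 mol%), BH3·SMe2, THF, −30 °C; MeOH quench
Reagents that add atoms: none
Why: Corey–Bakshi–Shibata reduction: catalyst-controlled 1,2-hydride delivery (vinyl as the large group) gives the (3S) carbinol, i.e. the syn (threo) amino alcohol, in the same sense as the Felkin–Anh preference.

Step 13
Reactants: 17 syn allylic alcohol
Product: 18 methacrylate
Conditions: methacryloyl chloride, Et3N, DMAP (cat.), CH2Cl2, 0 °C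
Reagents that add atoms: methacryloyl chloride, CC(=C)C(Cl)=O
Why: DMAP-catalysed O-acylation esterifies the secondary allylic alcohol while the carbamate N–H stays unreacted.

Step 14
Reactants: 18 methacrylate
Product: 19 butenolide
Conditions: second-generation Grubbs catalyst RuCl2(=CHPh)(H2IMes)(PCy3) (5 mol%), toluene, 80 °C
Reagents that add atoms: none
Why: Ring-closing metathesis between the vinyl group and the methacrylate closes the α-methyl butenolide with loss of ethene; the carbinol stereocentre is not involved.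

Step 15
Reactants: 19 butenolide
Product: 20 hydroxy lactone
Conditions: H2 (1 atm), Pd/C, EtOAc–MeOH, rt
Reagents that add atoms: none
Why: Catalytic hydrogenation adds H2 to the butenolide anti to the C5 side chain, giving the cis-2,4-disubstituted lactone (new methyl-bearing centre S), and hydrogenolysis cleaves the benzyl ether in the same operation.

Step 16
Reactants: 20 hydroxy lactone
Product: 21 iodide
Conditions: I2, PPh3, imidazole, CH2Cl2, 0 °C → rt
Reagents that add atoms: iodine, II
Why: Appel-type iodination (SN2 at the primary carbon) converts the alcohol into the iodide without touching carbamate or lactone.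

Step 17
Reactants: 21 iodide; 12 enol triflate
Product: 23 coupled cyclopentene carbamate, via alkylzinc iodide 22 (not isolated)
Conditions: Zn dust, DMF, rt; then 12, Pd2(dba)3 (2.5 mol%), SPhos (10 mol%), DMF, 40 °C
Reagents that add atoms: none
Why: Negishi sp3–sp2 cross-coupling: zinc inserts into the primary C–I bond (carbamate N–H and lactone tolerated) and zerovalent palladium with a bulky biaryl phosphine couples the alkylzinc with the enol triflate faster than β-hydride elimination; no stereocentre is affected.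

Step 18
Reactants: 23 coupled cyclopentene carbamate
Product: 24 spiro selenide
Conditions: N-(phenylseleno)phthalimide, camphorsulfonic acid (10 mol%), CH2Cl2, −20 °C → rt
Reagents that add atoms: N-(phenylseleno)phthalimide, O=C1N([Se]c2ccccc2)C(=O)c2ccccc12
Why: Electrophilic seleno-amidocyclisation of the alkenyl carbamate: the seleniranium ion is opened in Markovnikov 5-exo fashion by the carbamate nitrogen, which can reach the substituted alkene carbon only from the convex face (the concave face is covered by the lactone with its endo benzyloxy group and by the endo ethyl), so the spiro carbon forms with N exo and the pyrrolidine CH2 endo, and SePh ends trans to N on C7.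

Step 19
Reactants: 24 spiro selenide
Product: 25 allyl spiro carbamate
Conditions: Bu3SnCH2CH=CH2, AIBN, benzene, 80 °C
Reagents that add atoms: allyltributylstannane, C=CC[Sn](CCCC)(CCCC)CCCC
Why: Keck radical allylation: abstraction of PhSe gives a secondary cyclopentyl radical that adds to the allylstannane on the convex face, anti to its two endo neighbours (ethyl and the pyrrolidine CH2), which places allyl cis to nitrogen and trans to ethyl.

Step 20
Reactants: 25 allyl spiro carbamate
Product: 27 N-allyl diene, via amine trifluoroacetate 26 (not isolated)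
Conditions: CF3CO2H, CH2Cl2, 0 °C → rt; evaporate; then CH2=CHCH2Br, K2CO3, MeCN, 50 °C
Reagents that add atoms: allyl bromide, C=CCBr
Why: Acidolytic Boc cleavage followed by SN2 N-alkylation of the hindered secondary amine with the reactive allyl bromide; lactones, benzyl ether and the C-allyl group survive.

Step 21
Reactants: 27 N-allyl diene
Product: 30 O-benzyl azepine alkene, via diene ammonium tosylate 28 (not isolated), via azepine ammonium tosylate 29 (not isolated)
Conditions: TsOH·H2O (1.05 equiv), CH2Cl2; then second-generation Grubbs catalyst RuCl2(=CHPh)(H2IMes)(PCy3) (10 mol%), 40 °C; aq. NaHCO3 work-up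
Reagents that add atoms: none
Why: Ring-closing metathesis of the ammonium salt (protonation keeps the amine off ruthenium): the cis-disposed N-allyl and C-allyl groups close the seven-membered ring with loss of ethene, and no stereocentre is touched.

Step 22
Reactants: 30 O-benzyl azepine alkene
Product: 31 target CNP0260919.3
Conditions: H2 (3 atm), Pd(OH)2/C, EtOH, rt
Reagents that add atoms: none
Why: Heterogeneous hydrogenation saturates the ring alkene and hydrogenolysis cleaves the tertiary benzyl ether to the free alcohol; no stereocentre is created or epimerised.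

## Compound list

1 | (1R,5S)-2-oxabicyclo[3.3.0]oct-6-en-3-one (cis-fused) | O=C1C[C@H]2C=CC[C@H]2O1 | starting material
2 | potassium lactone enolate of 1 (not isolated) | [K+].[O-]C1=C[C@H]2C=CC[C@H]2O1 | intermediate
3 | 4-exo-hydroxy derivative of 1 (OH on the convex face, cis to H-5) | O=C1[C@H](O)[C@H]2C=CC[C@H]2O1 | intermediate
4 | 4-exo-benzyloxy derivative of 1 (benzyl ether of 3) | O=C1[C@H](OCc3ccccc3)[C@H]2C=CC[C@H]2O1 | intermediate
5 | lithium lactone enolate of 4 (not isolated) | [Li+].[O-]C1=C(OCc3ccccc3)[C@H]2C=CC[C@H]2O1 | intermediate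
6 | (1R,4S,5S)-4-(benzyloxy)-4-methyl-2-oxabicyclo[3.3.0]oct-6-en-3-one (Me exo, OBn endo) | O=C1[C@@](C)(OCc3ccccc3)[C@H]2C=CC[C@H]2O1 | intermediate
7 | 4-endo-(benzyloxy)-4-exo-methyl-2-oxabicyclo[3.3.0]oct-6-ene-3,8-dione (ring fusion as in 6) | O=C1[C@@](C)(OCc3ccccc3)[C@H]2C=CC(=O)[C@H]2O1 | intermediate
8 | 4-endo-(benzyloxy)-8-exo-ethyl-8-endo-hydroxy-4-exo-methyl-2-oxabicyclo[3.3.0]oct-6-en-3-one | O=C1[C@@](C)(OCc3ccccc3)[C@H]2C=C[C@](O)(CC)[C@H]2O1 | intermediate
9 | 4-endo-(benzyloxy)-8-ethyl-4-exo-methyl-2-oxabicyclo[3.3.0]oct-7-ene-3,6-dione | O=C1[C@@](C)(OCc3ccccc3)[C@H]2C(=O)C=C(CC)[C@H]2O1 | intermediate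
10 | 4-endo-(benzyloxy)-8-endo-ethyl-4-exo-methyl-2-oxabicyclo[3.3.0]octane-3,6-dione | O=C1[C@@](C)(OCc3ccccc3)[C@H]2C(=O)C[C@@H](CC)[C@H]2O1 | intermediate
11 | potassium C6=C7 enolate of 10 (not isolated) | [K+].O=C1[C@@](C)(OCc3ccccc3)[C@H]2C([O-])=C[C@@H](CC)[C@H]2O1 | intermediate
12 | 4-endo-(benzyloxy)-8-endo-ethyl-4-exo-methyl-3-oxo-2-oxabicyclo[3.3.0]oct-6-en-6-yl trifluoromethanesulfonate | O=C1[C@@](C)(OCc3ccccc3)[C@H]2C(OS(=O)(=O)C(F)(F)F)=C[C@@H](CC)[C@H]2O1 | intermediate
13 | N-Boc-L-homoserine, (2S)-2-[(tert-butoxycarbonyl)amino]-4-hydroxybutanoic acid | CC(C)(C)OC(=O)N[C@@H](CCO)C(=O)O | starting material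
14 | N-Boc-O-benzyl-L-homoserine | CC(C)(C)OC(=O)N[C@@H](CCOCc1ccccc1)C(=O)O | intermediate
15 | tert-butyl N-[(2S)-4-(benzyloxy)-1-[methoxy(methyl)amino]-1-oxobutan-2-yl]carbamate | CC(C)(C)OC(=O)N[C@@H](CCOCc1ccccc1)C(=O)N(C)OC | intermediate
16 | tert-butyl N-[(4S)-6-(benzyloxy)-3-oxohex-1-en-4-yl]carbamate | CC(C)(C)OC(=O)N[C@@H](CCOCc1ccccc1)C(=O)C=C | intermediate
17 | tert-butyl N-[(3S,4S)-6-(benzyloxy)-3-hydroxyhex-1-en-4-yl]carbamate (syn amino alcohol) | CC(C)(C)OC(=O)N[C@@H](CCOCc1ccccc1)[C@@H](O)C=C | intermediate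
18 | (3S,4S)-6-(benzyloxy)-4-[(tert-butoxycarbonyl)amino]hex-1-en-3-yl 2-methylprop-2-enoate | CC(C)(C)OC(=O)N[C@@H](CCOCc1ccccc1)[C@@H](OC(=O)C(C)=C)C=C | intermediate
19 | tert-butyl N-[(1S)-3-(benzyloxy)-1-[(2S)-4-methyl-5-oxo-2,5-dihydrofuran-2-yl]propyl]carbamate | CC(C)(C)OC(=O)N[C@@H](CCOCc1ccccc1)[C@H]2OC(=O)C(C)=C2 | intermediate
20 | tert-butyl N-[(1S)-3-hydroxy-1-[(2S,4S)-4-methyl-5-oxooxolan-2-yl]propyl]carbamate (cis lactone) | CC(C)(C)OC(=O)N[C@@H](CCO)[C@H]1OC(=O)[C@@H](C)C1 | intermediate
21 | tert-butyl N-[(1S)-3-iodo-1-[(2S,4S)-4-methyl-5-oxooxolan-2-yl]propyl]carbamate | CC(C)(C)OC(=O)N[C@@H](CCI)[C@H]1OC(=O)[C@@H](C)C1 | intermediate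
22 | alkylzinc iodide from 21, C–I replaced by C–ZnI (not isolated) | CC(C)(C)OC(=O)N[C@@H](CC[Zn]I)[C@H]1OC(=O)[C@@H](C)C1 | intermediate
23 | tert-butyl N-[(1S)-3-[4-endo-(benzyloxy)-8-endo-ethyl-4-exo-methyl-3-oxo-2-oxabicyclo[3.3.0]oct-6-en-6-yl]-1-[(2S,4S)-4-methyl-5-oxooxolan-2-yl]propyl]carbamate | O=C1[C@@](C)(OCc3ccccc3)[C@H]2C(CC[C@H](NC(=O)OC(C)(C)C)[C@H]4OC(=O)[C@@H](C)C4)=C[C@@H](CC)[C@H]2O1 | intermediate
24 | tert-butyl 4-endo-(benzyloxy)-8-endo-ethyl-4-exo-methyl-5'-[(2S,4S)-4-methyl-5-oxooxolan-2-yl]-3-oxo-7-endo-(phenylselanyl)spiro[2-oxabicyclo[3.3.0]octane-6,2'-pyrrolidine]-1'-carboxylate, (5'S), N-1' on the exo face of C6 | CC[C@H]1[C@H]2OC(=O)[C@@](C)(OCc5ccccc5)[C@H]2[C@@]3(CC[C@@H]([C@@H]4C[C@H](C)C(=O)O4)N3C(=O)OC(C)(C)C)[C@H]1[Se]c6ccccc6 | intermediate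
25 | as 24 but with 7-exo-(prop-2-enyl) in place of SePh (allyl cis to N, trans to ethyl) | CC[C@H]1[C@H]2OC(=O)[C@@](C)(OCc5ccccc5)[C@H]2[C@@]3(CC[C@@H]([C@@H]4C[C@H](C)C(=O)O4)N3C(=O)OC(C)(C)C)[C@@H]1CC=C | intermediate
26 | trifluoroacetate salt of the N–H spiro amine from 25 (not isolated) | CC[C@H]1[C@H]2OC(=O)[C@@](C)(OCc5ccccc5)[C@H]2[C@@]3(CC[C@@H]([C@@H]4C[C@H](C)C(=O)O4)N3)[C@@H]1CC=C.OC(=O)C(F)(F)F | intermediate
27 | N-1'-(prop-2-enyl) derivative of that amine (N-allyl, C-allyl diene) | CC[C@H]1[C@H]2OC(=O)[C@@](C)(OCc5ccccc5)[C@H]2[C@@]3(CC[C@@H]([C@@H]4C[C@H](C)C(=O)O4)N3CC=C)[C@@H]1CC=C | intermediate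
28 | 4-methylbenzenesulfonate salt of 27 (not isolated) | CC[C@H]1[C@H]2OC(=O)[C@@](C)(OCc5ccccc5)[C@H]2[C@@]3(CC[C@@H]([C@@H]4C[C@H](C)C(=O)O4)N3CC=C)[C@@H]1CC=C.Cc1ccc(cc1)S(=O)(=O)O | intermediate
29 | 4-methylbenzenesulfonate salt of 30 (not isolated) | CC[C@H]1[C@H]2OC(=O)[C@@](C)(OCc5ccccc5)[C@H]2[C@]23CC[C@@H]([C@@H]4C[C@H](C)C(=O)O4)N2C/C=C\C[C@H]13.Cc1ccc(cc1)S(=O)(=O)O | intermediate
30 | O-benzyl ether of the target with a Z C=C in the azepine ring (N–CH2–CH=CH–CH2), all stereocentres as in 31 | CC[C@H]1[C@H]2OC(=O)[C@@](C)(OCc5ccccc5)[C@H]2[C@]23CC[C@@H]([C@@H]4C[C@H](C)C(=O)O4)N2C/C=C\C[C@H]13 | intermediate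
31 | CNP0260919.3 | CC[C@H]1[C@H]2OC(=O)[C@@](C)(O)[C@H]2[C@]23CC[C@@H]([C@@H]4C[C@H](C)C(=O)O4)N2CCCC[C@H]13 | target

## Step count and risks

Total step count: 22. Longest linear sequence: 14 steps (steps 1–8 then 17–22; the branch of steps 9–16 then 17–22 is also 14).

Steps most likely to fail:

Step 4. The allylic oxidation may give the transposed enone or attack the benzylic CH2 of the ether. The fallback sets out from 6 and comes back at 9. Epoxidation of 6 with mCPBA on the convex face gives the exo-epoxide F1. Base-induced isomerisation with Et2Al(tmp) (diethylaluminium 2,2,6,6-tetramethylpiperidide), which abstracts the syn hydrogen of the C8 methylene, gives the allylic alcohol F2 with oxygen already at C6. Dess–Martin oxidation gives the enone F3. Conjugate addition of Et2CuLi in the presence of Me3SiCl gives the silyl enol ether F4, and Saegusa–Ito dehydrogenation with Pd(OAc)2 restores the C7=C8 double bond to give 9. Oxygen is thus placed by epoxide isomerisation and ethyl by conjugate addition, not by C–H oxidation and 1,2-addition/transposition.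

Step 18 (and with it the facial selectivity of step 19). The anti addition needs selenium on the concave face, and nitrogen has to form a congested tetrasubstituted centre. The fallback sets out from 10 and comes back at 31; it replaces electrophilic cyclisation and radical allylation by a conjugate addition whose neighbouring centre is set under thermodynamic control. Vilsmeier–Haack–Arnold bromoformylation of 10 (PBr3, DMF) gives the β-bromo enal F5. Negishi coupling with 22 gives the enal F6. CF3CO2H then NaHCO3 frees the primary amine, which closes by intramolecular aza-Michael addition (5-exo-trig, from the convex face) to the spiro amino aldehyde F7; its epimerisable formyl group settles exo, trans to ethyl and cis to nitrogen. Wittig methylenation (Ph3P=CH2) gives the vinyl amine F8. N-alkylation with but-3-enyl triflate gives the diene F9. RCM (same catalyst, ammonium salt) gives the isomeric azepine alkene F10, and H2 with Pd(OH)2/C gives 31.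

Step 12. Coordination of the carbamate to borane may erode the catalyst control and give syn/anti mixtures. The fallback sets out from 16 and comes back at 18. Chelation-controlled reduction with LiAlH(OtBu)3 in EtOH at −78 °C gives the anti allylic alcohol F11. Mitsunobu esterification with methacrylic acid (PPh3, DIAD) inverts the carbinol centre and delivers 18 directly.

Further compounds
F1 | step 4 | 6,7-exo-epoxide of 6 | O=C1[C@@](C)(OCc3ccccc3)[C@H]2[C@@H]4O[C@@H]4C[C@H]2O1
F2 | step 4 | 4-endo-(benzyloxy)-6-exo-hydroxy-4-exo-methyl-2-oxabicyclo[3.3.0]oct-7-en-3-one | O=C1[C@@](C)(OCc3ccccc3)[C@H]2[C@H](O)C=C[C@H]2O1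
F3 | step 4 | 4-endo-(benzyloxy)-4-exo-methyl-2-oxabicyclo[3.3.0]oct-7-ene-3,6-dione | O=C1[C@@](C)(OCc3ccccc3)[C@H]2C(=O)C=C[C@H]2O1
F4 | step 4 | 4-endo-(benzyloxy)-8-exo-ethyl-4-exo-methyl-6-(trimethylsilyloxy)-2-oxabicyclo[3.3.0]oct-6-en-3-one | O=C1[C@@](C)(OCc3ccccc3)[C@H]2C(O[Si](C)(C)C)=C[C@H](CC)[C@H]2O1
F5 | step 18 | 4-endo-(benzyloxy)-6-bromo-8-endo-ethyl-4-exo-methyl-3-oxo-2-oxabicyclo[3.3.0]oct-6-ene-7-carbaldehyde | O=C1[C@@](C)(OCc3ccccc3)[C@H]2C(Br)=C(C=O)[C@@H](CC)[C@H]2O1
F6 | step 18 | 7-formyl analogue of 23 (enal carrying the Boc-amino lactone chain at C6) | O=C1[C@@](C)(OCc3ccccc3)[C@H]2C(CC[C@H](NC(=O)OC(C)(C)C)[C@H]4OC(=O)[C@@H](C)C4)=C(C=O)[C@@H](CC)[C@H]2O1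
F7 | step 18 | N–H spiro-pyrrolidine with 7-exo-formyl (N exo at the spiro carbon, CHO cis to N) | CC[C@H]1[C@H]2OC(=O)[C@@](C)(OCc5ccccc5)[C@H]2[C@@]3(CC[C@@H]([C@@H]4C[C@H](C)C(=O)O4)N3)[C@@H]1C=O
F8 | step 18 | N–H spiro-pyrrolidine with 7-exo-vinyl | CC[C@H]1[C@H]2OC(=O)[C@@](C)(OCc5ccccc5)[C@H]2[C@@]3(CC[C@@H]([C@@H]4C[C@H](C)C(=O)O4)N3)[C@@H]1C=C
F9 | step 18 | N-(but-3-enyl) 7-exo-vinyl diene | CC[C@H]1[C@H]2OC(=O)[C@@](C)(OCc5ccccc5)[C@H]2[C@@]3(CC[C@@H]([C@@H]4C[C@H](C)C(=O)O4)N3CCC=C)[C@@H]1C=C
F10 | step 18 | O-benzyl ether of the target with a Z C=C next to the ring-fusion CH (N–CH2–CH2–CH=CH) | CC[C@H]1[C@H]2OC(=O)[C@@](C)(OCc5ccccc5)[C@H]2[C@]23CC[C@@H]([C@@H]4C[C@H](C)C(=O)O4)N2CC/C=C\[C@H]13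
F11 | step 12 | tert-butyl N-[(3R,4S)-6-(benzyloxy)-3-hydroxyhex-1-en-4-yl]carbamate (anti amino alcohol) | CC(C)(C)OC(=O)N[C@@H](CCOCc1ccccc1)[C@H](O)C=C
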